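**Plan**

- The benzene ring of the target carries OMe and O-acyl on para carbons, CH3 on the carbon next to C-OMe, the oxirane-bearing carbon next to C-O-acyl, and two ring CH. This is the pattern a Dötz benzannulation delivers, so the retrosynthesis cuts the aryl O-acyl bond and three ring bonds: C(OMe)-CH, C(oxiranyl)-C(O) and C(O)-CH.
- What remains is a chromium methoxy(isopropenyl)carbene (carbene carbon, C(CH3)=CH2 and one CO ligand supply four ring carbons) and an enantiopure 2-ethynyloxirane (two ring carbons). The alkyne is cut further at the primary ester, at the oxirane C-O bonds and at the C(sp)-C(sp2) bond.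
- Forward: the carbene complex is made in one pot. The enynol is joined by Sonogashira coupling, the oxirane ring closes by Sharpless epoxidation, the side-chain ester is added and silicon is removed. The benzene ring closes last, and the new phenol is acylated in the same flask.
- Stereochemistry: the single quaternary stereocentre comes from the tartrate in the Sharpless epoxidation and is a spectator afterwards. Its descriptor changes from R to S on acylation only because the CIP ranking of the two CH2O arms reverses.

Key step: step 6

Remark: in the SMILES of the chromium compounds the terminal carbonyl ligands are written formally as Cr=C=O.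
Assumption: the 2-alkynyl allylic alcohol is taken to follow the usual facial rule of the Sharpless epoxidation, as 2-methylallyl alcohol does, so D-(−)-tartrate is chosen to give the (R)-epoxy alcohol.

Step 1
Reactants: 1 2-bromopropene; 2 chromium hexacarbonyl
Product: 5 pentacarbonyl[methoxy(prop-1-en-2-yl)carbene]chromium(0), via isopropenyllithium 3 (not isolated), via lithium acylchromate 4 (not isolated)
Conditions: t-BuLi (2 equiv), Et2O, −78 °C; add to 2 in Et2O, 0 °C to rt; then Me3OBF4, CH2Cl2, 0 °C
Reagents that add atoms: trimethyloxonium tetrafluoroborate, C[O+](C)C.F[B-](F)(F)F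
Why: Fischer carbene synthesis, in which bromine-lithium exchange gives the alkenyllithium, this adds to a CO ligand to give the acyl chromate, and the hard oxonium salt methylates the acyl oxygen; no stereocentre is formed.

Step 2
Reactants: 6 2-bromoprop-2-en-1-ol; 7 trimethylsilylacetylene
Product: 8 2-methylidene-4-(trimethylsilyl)but-3-yn-1-ol
Conditions: PdCl2(PPh3)2 (2 mol %), CuI (4 mol %), Et3N, THF, rt
Reagents that add atoms: none
Why: Sonogashira coupling of a 1,1-disubstituted vinyl bromide with a terminal alkyne should proceed under mild conditions, tolerate the free allylic hydroxyl and leave the C-Si bond intact.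

Step 3
Reactants: 8 2-methylidene-4-(trimethylsilyl)but-3-yn-1-ol
Product: 9 [(2R)-2-[(trimethylsilyl)ethynyl]oxiran-2-yl]methanol
Conditions: Ti(OiPr)4 (10 mol %), D-(−)-DIPT (12 mol %), t-BuOOH, 4 Å MS, CH2Cl2, −20 °C
Reagents that add atoms: tert-butyl hydroperoxide, CC(C)(C)OO
Why: Sharpless asymmetric epoxidation, in which the allylic hydroxyl binds the titanium tartrate and the peroxide oxygen is delivered to one face of the alkene only (the alkyne is inert), the D-(−)-tartrate selecting the face that gives the (R)-configured quaternary oxirane carbon.

Step 4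
Reactants: 9 [(2R)-2-[(trimethylsilyl)ethynyl]oxiran-2-yl]methanol; 10 isobutyric anhydride
Product: 11 [(2S)-2-[(trimethylsilyl)ethynyl]oxiran-2-yl]methyl 2-methylpropanoate
Conditions: Et3N, DMAP (cat.), CH2Cl2, 0 °C
Reagents that add atoms: none
Why: DMAP-catalysed acylation of the primary alcohol runs without alkoxide formation, so no Payne rearrangement can scramble the quaternary centre, and the change of descriptor from R to S is a CIP ranking effect only.

Step 5
Reactants: 11 [(2S)-2-[(trimethylsilyl)ethynyl]oxiran-2-yl]methyl 2-methylpropanoate
Product: 12 [(2S)-2-ethynyloxiran-2-yl]methyl 2-methylpropanoate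
Conditions: TBAF, AcOH (1:1), THF, 0 °C
Reagents that add atoms: none
Why: Fluoride-induced protodesilylation of the alkynylsilane, buffered with acetic acid so that the medium stays non-basic and the primary ester and the oxirane should survive.

Step 6
Reactants: 5 pentacarbonyl[methoxy(prop-1-en-2-yl)carbene]chromium(0); 12 [(2S)-2-ethynyloxiran-2-yl]methyl 2-methylpropanoate; 10 isobutyric anhydride
Product: 14 2-[(2S)-2-[(isobutyryloxy)methyl]oxiran-2-yl]-4-methoxy-5-methylphenyl isobutyrate (CNP0237100.1), via phenol 13 (not isolated)
Conditions: Et3N, THF (degassed), 55 °C; then air, rt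
Reagents that add atoms: none
Why: Thermal loss of one cis CO from 5 lets alkyne 12 coordinate and insert into the Cr=C bond with its CH terminus bonding to the carbene carbon, a CO ligand then inserts to give an η4-dienylketene, 6π-electrocyclic closure onto the isopropenyl CH2 gives a cyclohexadienone that tautomerises to phenol 13, and 10 with Et3N acylates this phenol as it forms. The closest known reaction type is the Dötz benzannulation of alkenyl(alkoxy)carbene chromium complexes with terminal alkynes run with an anhydride and a tertiary amine for acylation in the flask, applied here to an alkyne with a quaternary propargylic oxirane. The benzene ring closes by 6π-electrocyclisation of the chromium-bound dienylketene, after which three new ring bonds are in place (C-OMe carbon to CH, oxiranyl carbon to C-O, C-O carbon to CH). No stereocentre is formed and the quaternary oxirane carbon changes no bond, so its configuration should carry over unchanged. The step needs regioselective insertion, secured by the terminal alkyne, whose bulky oxirane-bearing carbon avoids the carbene carbon and so ends next to the CO-derived carbon, and it needs phenol formation over cyclopentannulation or furan formation, secured by the alkenyl carbene in THF. Immediate acylation keeps the ortho phenol from opening the benzylic oxirane, and air then removes the Cr(CO)3 group from the arene.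

**Compound list**

1 | 2-bromopropene | CC(Br)=C | starting material
2 | chromium hexacarbonyl | O=C=[Cr](=C=O)(=C=O)(=C=O)(=C=O)=C=O | starting material
3 | isopropenyllithium (prop-1-en-2-yllithium) | [Li]C(C)=C | intermediate
4 | lithium pentacarbonyl(2-methylprop-2-enoyl)chromate (acyl chromate) | [Li+].[O-]C(C(C)=C)=[Cr](=C=O)(=C=O)(=C=O)(=C=O)=C=O | intermediate
5 | pentacarbonyl[methoxy(prop-1-en-2-yl)carbene]chromium(0) | COC(C(C)=C)=[Cr](=C=O)(=C=O)(=C=O)(=C=O)=C=O | intermediate
6 | 2-bromoprop-2-en-1-ol | OCC(Br)=C | starting material
7 | trimethylsilylacetylene | C#C[Si](C)(C)C | starting material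
8 | 2-methylidene-4-(trimethylsilyl)but-3-yn-1-ol | C[Si](C)(C)C#CC(=C)CO | intermediate
9 | [(2R)-2-[(trimethylsilyl)ethynyl]oxiran-2-yl]methanol | C[Si](C)(C)C#C[C@@]1(CO)CO1 | intermediate
10 | isobutyric anhydride | CC(C)C(=O)OC(=O)C(C)C | starting material
11 | [(2S)-2-[(trimethylsilyl)ethynyl]oxiran-2-yl]methyl 2-methylpropanoate | C[Si](C)(C)C#C[C@@]1(COC(=O)C(C)C)CO1 | intermediate
12 | [(2S)-2-ethynyloxiran-2-yl]methyl 2-methylpropanoate | C#C[C@@]1(COC(=O)C(C)C)CO1 | intermediate
13 | [(2S)-2-(2-hydroxy-5-methoxy-4-methylphenyl)oxiran-2-yl]methyl 2-methylpropanoate (phenol formed in the flask, at first as its Cr(CO)3 arene complex) | COc1cc([C@@]2(COC(=O)C(C)C)CO2)c(O)cc1C | intermediate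
14 | 2-[(2S)-2-[(isobutyryloxy)methyl]oxiran-2-yl]-4-methoxy-5-methylphenyl isobutyrate (CNP0237100.1) | COc1cc([C@@]2(COC(=O)C(C)C)CO2)c(OC(=O)C(C)C)cc1C | target

**Count**

Total steps: 6. Longest linear sequence: 5 steps (steps 2 to 6, from 2-bromoprop-2-en-1-ol); step 1 is a one-step side branch that joins at step 6.

**Steps most likely to fail**

Step 6. The chromium dienylketene may be diverted before ring closure, the hindered alkyne may insert sluggishly, or the oxirane may be opened by the chromium fragment or by the phenol before acylation catches it. The fallback keeps the same benzannulation but carries the oxirane carbons through it as an alkene and sets the stereocentre last. It sets out from 8, which is acylated with 10 (Et3N, DMAP) to 2-methylidene-4-(trimethylsilyl)but-3-yn-1-yl 2-methylpropanoate F1 and desilylated (TBAF, AcOH) to 2-methylidenebut-3-yn-1-yl 2-methylpropanoate F2. Benzannulation of F2 with 5 in the presence of 10 and Et3N should pass through 2-(2-hydroxy-5-methoxy-4-methylphenyl)prop-2-en-1-yl 2-methylpropanoate F3 and give 2-[3-(isobutyryloxy)prop-1-en-2-yl]-4-methoxy-5-methylphenyl isobutyrate F4. Shi epoxidation of this 1,1-disubstituted aryl alkene (chiral ketone of the enantiomeric series that delivers the S oxirane, Oxone, buffer near pH 8) would come back to the route at 14.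

Step 3. The conjugated 1,1-disubstituted alkene may be epoxidised slowly, so that titanium-promoted opening of the 2,2-disubstituted epoxy alcohol or incomplete facial control erodes the material. The fallback makes the quaternary centre by desymmetrisation instead. It sets out from 7, whose lithium acetylide (n-BuLi, THF, −78 °C) is added to commercial 2,2-dimethyl-1,3-dioxan-5-one to give 2,2-dimethyl-5-[(trimethylsilyl)ethynyl]-1,3-dioxan-5-ol F5. Aqueous acetic acid should free 2-[(trimethylsilyl)ethynyl]propane-1,2,3-triol F6. A lipase with vinyl isobutyrate acylates one of the two enantiotopic primary hydroxyls to give (2S)-2-hydroxy-2-(hydroxymethyl)-4-(trimethylsilyl)but-3-yn-1-yl 2-methylpropanoate F7; the lipase is chosen for this sense, and the opposite sense would be reached by enzymatic hydrolysis of the bis-isobutyrate. Tosylation of the remaining primary hydroxyl (TsCl, pyridine, 0 °C) gives (2R)-2-hydroxy-2-[(tosyloxy)methyl]-4-(trimethylsilyl)but-3-yn-1-yl 2-methylpropanoate F8, and DBU closes the oxirane from the tertiary hydroxyl to return to the route at 11.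

Step 5. Fluoride may attack or shift the primary ester, or open the oxirane, during desilylation, and the small alkyne may be lost on concentration. The fallback removes silicon before the sensitive groups exist. It sets out from 8, which K2CO3 in methanol desilylates to 2-methylidenebut-3-yn-1-ol F9, kept in solution. Sharpless epoxidation with D-(−)-DIPT should give [(2R)-2-ethynyloxiran-2-yl]methanol F10, which is not isolated but acylated in the same flask with 10 (Et3N, DMAP) to come back to the route at 12.

**Further compounds**

F1 | step 6 | 2-methylidene-4-(trimethylsilyl)but-3-yn-1-yl 2-methylpropanoate | C[Si](C)(C)C#CC(=C)COC(=O)C(C)C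
F2 | step 6 | 2-methylidenebut-3-yn-1-yl 2-methylpropanoate | C#CC(=C)COC(=O)C(C)C
F3 | step 6 | 2-(2-hydroxy-5-methoxy-4-methylphenyl)prop-2-en-1-yl 2-methylpropanoate | COc1cc(C(=C)COC(=O)C(C)C)c(O)cc1C
F4 | step 6 | 2-[3-(isobutyryloxy)prop-1-en-2-yl]-4-methoxy-5-methylphenyl isobutyrate | COc1cc(C(=C)COC(=O)C(C)C)c(OC(=O)C(C)C)cc1C
F5 | step 3 | 2,2-dimethyl-5-[(trimethylsilyl)ethynyl]-1,3-dioxan-5-ol | CC1(C)OCC(O)(C#C[Si](C)(C)C)CO1
F6 | step 3 | 2-[(trimethylsilyl)ethynyl]propane-1,2,3-triol | OCC(O)(CO)C#C[Si](C)(C)C
F7 | step 3 | (2S)-2-hydroxy-2-(hydroxymethyl)-4-(trimethylsilyl)but-3-yn-1-yl 2-methylpropanoate | C[Si](C)(C)C#C[C@@](O)(COC(=O)C(C)C)CO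
F8 | step 3 | (2R)-2-hydroxy-2-[(tosyloxy)methyl]-4-(trimethylsilyl)but-3-yn-1-yl 2-methylpropanoate | C[Si](C)(C)C#C[C@@](O)(COC(=O)C(C)C)COS(=O)(=O)c1ccc(C)cc1
F9 | step 5 | 2-methylidenebut-3-yn-1-ol | C#CC(=C)CO
F10 | step 5 | [(2R)-2-ethynyloxiran-2-yl]methanol | C#C[C@@]1(CO)CO1
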